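In millimolar we can state what the dusk and noon runs share.

| flask | starting material | protic impurity | remark | time |
|---|---|---|---|---|
| dusk | 32 mM (in portions, 2) | 9.6 mM | the very flask that is asked about, followed so far; portions every 1.2 s |  |
| noon | 64 mM (in portions, 2) | 9.6 mM | run made earlier; portions every 1.2 s |  |
| flask | 32 mM (in portions, 2) | 9.60 mM | the portions of starting material follow each other after 1.2 s, the first at the start | 15 min |

- dusk (time / min: starting material / %, ring / %): 0.250: 4, 61; 0.500: 0, 68; 1.33: 0, 66; 3.00: 0, 64
- noon (time / min: starting material / %, ring / %): 4.00: 1, 54; 8.00: 1, 54; 12.0: 1, 55; 15.0: 1, 56

(readings scatter by 1.5 percentage points)

- the earlier runs were read with a standard deviation of 1.5 percentage points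
- a reading or a percentage of ring counts all its forms, free or not
- the reaction counts as stopped when no species that holds the starting material changes by six tenths of a point or more over the second half of the time

* at 15 min, what has stopped the reaction, if anything has (forward and back rates have come level / it is still moving / all of the starting material has reacted)
* conversion of starting material at 15 min
* amount of ring at 15 min, in percent of the starting material charged

Two rates compete for each molecule of starting material. Ring closing has a rate per molecule that does not depend on concentration. A loss in which two molecules meet has a rate per molecule that rises with c(starting material). This is our guess, and it fits the direction of the runs: at the larger charge of noon, mean ring reads 54.8%, less than the 66.0% of dusk.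

So we freeze c(starting material) at its charge and define the level concentration: the charge at which ring and everything else come out equal, charge times ring over non-ring. This is a rough effective molarity. Dusk gives 62.1 mM and noon gives 77.4 mM, more than dusk, because the frozen concentration is crude. We take the mean, 69.8 mM.

Our ring share is level concentration over level concentration plus charge, which gives 68.6% for the flask. Starting material reads 0% at 0.500 min, so we expect it to have reacted completely.

The forecast says forward and back rates have come level, with conversion 99.5% and ring 62%, holding that ring “it is relaxing downward”.

    starting material → ring (k = 0.160 s⁻¹)
    crystals ⇌ ring, rate k2*(cs2 - [ring]) while solid is left; crystals form when [ring] > cs2 (solubility = 20.0 mM, k = 12.0 s⁻¹)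
    starting material + protic impurity → quenched substrate (k = 1.20 M⁻¹ s⁻¹)
    2 starting material → open dimer (k = 2.70 M⁻¹ s⁻¹)

The flask gives all of the starting material has reacted, with conversion 100% and ring 66.9%, against our 68.6%. The forecast parts from it on the ending: in the flask 0% of the starting material is left at 15.0 min, and no step of the scheme runs back to it. At 54 mM, the level concentration gives 56.4%, and that neighbour flask holds 57.5%. The main reason for the lost ring is pairing: the flask run without the path to open dimer reaches 93.9% of ring instead of 66.9%, which is 82% of what is missing.

(The earlier runs and the new flask come from a simulation with made-up constants, noise included.)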